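Comparing what Z gains with what J loses gave me the number I needed for these flasks.

| flask | D | L | temperature | remark | time |
|---|---|---|---|---|---|
| noon | 0.070 M | 2 equiv | 20 °C | run made earlier |  |
| autumn | 0.11 M | 2 equiv | 50 °C | run made earlier |  |
| west | 0.050 M | 2.00 equiv |  | at 25 °C until 80 s, from then on at 75 °C | 2.0 min |
| north | 0.050 M | 2.00 equiv | 75 °C |  | 2.0 min |
| south-east | 0.050 M | 2.00 equiv | 25 °C |  | 2.0 min |
| south | 0.050 M | 2.00 equiv | 50 °C |  | 2.0 min |

| run | time / min | J / % | Z / % |
|---|---|---|---|
| noon | 4.00 | 9 | 8 |
| noon | 8.00 | 3 | 21 |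
| noon | 12.0 | 0 | 29 |
| noon | 15.0 | 0 | 31 |
| noon | 20.0 | 0 | 31 |
| noon | 25.0 | 0 | 33 |
| noon | 30.0 | 0 | 34 |
| autumn | 0.500 | 0 | 8 |
| autumn | 1.00 | 0 | 10 |
| autumn | 1.50 | 1 | 12 |
| autumn | 3.00 | 0 | 11 |
| autumn | 5.00 | 0 | 10 |
| autumn | 6.00 | 0 | 9 |

(scatter of a reading: 1.5 percentage points)

- percent here means D units held: one Z counts as two

1. the flask with the highest share of J in all that became J or Z ("all alike" if they lie within 1.5 percentage points) (west / north / south-east / south / all alike)
2. share of J in all that became J or Z, west
3. share of J in all that became J or Z, north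
4. share of J in all that became J or Z, south-east
5. share of J in all that became J or Z, south

Between 4.00 min and 8.00 min of the noon run, Z gained 13 percentage points while J lost 6 points, a ratio of 2.17 in which time has dropped out. A Z holds two D units, so I read each lost J as taking one more D with it. J's loss should then go with c(D), and at nearly steady c(D) it is pseudo-first-order in J:

k = ln(J early / J late) / time between = 0.275 min⁻¹, at c(D) near 0.0557 M

For south-east I scaled k to c(D) = 0.050 M and allowed a guessed factor of 1.41 for the warmer flask, since the readings show no J decay at another temperature. Then I multiplied by the time: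

N = 0.275 min⁻¹ × 0.050 M / 0.0557 M × 1.41 × 2.0 min = 0.698

This is the ageing number, the time of reading counted in lifetimes of J. If J is made evenly and lost at the rate k, then counting Z in D units, where each lost J appears as 2 units, gives

Z/J = 2 × (N / (1 − exp(−N)) − 1) = 0.779

so the share of J is

1 / (1 + Z/J) = 56.2%

As a test, the same formula with N = k × 4.00 min = 1.10 gives the noon run a Z/J of 1.30, higher than the 0.889 read there, and each of those two readings carries a scatter of 1.5 points. But one number was not enough, because N assumes J is still being made. In the autumn run Z read from 12% down to 9% from 1.50 min on, a mean of 0.105 with no further rise, and J read 0% at 3.00 min. So I expected south, north and west far below 56.2%.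

The forecast gave south-east as highest, with 68% there, 5% in south, 2% in west and 1% in north, reasoning that “the faster rate and the dilution roughly offset”, and its south-east share stands above my 56.2%.

The flasks gave south-east as highest, with 53.4% there, 0.176% in south, 0% in west and 0% in north.

    D + L + J → 2 J (k = 48.0 M⁻² s⁻¹, Ea = 48.0 kJ mol⁻¹)
    D + J → Z (k = 1.00 M⁻¹ s⁻¹, Ea = 67.0 kJ mol⁻¹)
    D + L → J (k = 0.00230 M⁻¹ s⁻¹, Ea = 55.0 kJ mol⁻¹)
    L → Q (k = 0.200 s⁻¹, Ea = 78.0 kJ mol⁻¹)
    (constants at 50 °C)

In south-east, Z/J stood at 0.871 at 2.00 min, above my reckoned 0.779. The same flask read at 30 s has a share of 85.4%, and N scaled to that time, 0.174, gives 84.8%. In south-east at 0.548 min, L passed into Q 340 times as fast as it was used by D + L + J → 2 J. At 2.00 min, south-east held 12% of its L and 98.9% of its D.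

The runs stem from a simulated flask for substances that don't exist; scatter was added.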